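## Retrosynthetic overview

1. Target ⇐ 3,4-diacylated 1,5-quinide with three phenol acetates: aqueous HCl opens the γ-lactone (frees 5-OH and CO2H) and removes the ArOAc groups last.
2. O-3 caffeoyl ester ⇐ acyl-chloride esterification of the equatorial 3-OH. O-4 p-coumaroyl ester ⇐ axial-selective hydrolytic opening of a 3,4-fused cyclic ortho ester that already carries the coumaroyl carbon skeleton.
3. Key disconnection: that ortho ester–lactone ⇐ (−)-quinic acid + a triethyl ortho-cinnamate in one pot. Ring order: γ-lactone (C-1 CO–O-5) first, then the 1,3-dioxolane (O-3/O-4). The cyclohexane ring and all four stereocentres come from quinic acid; both arene rings are bought.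
4. Ortho ester ⇐ Heck coupling of 4-iodophenyl acetate with triethyl orthoacrylate. Acyl chloride ⇐ caffeic acid (Ac2O, then (COCl)2 in situ).

Assumption: the target is 3-O-(E)-caffeoyl-4-O-(E)-p-coumaroyl-(−)-quinic acid (quinic acid numbering; 1-OH, O-3, O-4 on one face, 5-OH and CO2H on the other), and compounds 1, 2, 4 and 7 are taken as catalogue chemicals.

## Route

Step 1
Reactants: 1 4-iodophenyl acetate; 2 triethyl orthoacrylate (3,3,3-triethoxyprop-1-ene)
Product: 3 4-[(E)-3,3,3-triethoxyprop-1-en-1-yl]phenyl acetate (triethyl (E)-4-acetoxy-orthocinnamate)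
Conditions: Pd(OAc)2 (2 mol %), P(o-tol)3 (4 mol %), NaOAc (1.5 equiv), DMF, 90 °C; Et3N-deactivated silica
Reagents that add atoms: none
Why: Mizoroki–Heck reaction: the aryl group adds to the unsubstituted alkene terminus and syn-β-hydride elimination can only use the benzylic hydrogen (the ortho-ester carbon has none), giving the E-alkene, while the base-stable ortho ester and the aryl acetate survive the acetate-buffered medium.

Step 2
Reactants: 4 (−)-quinic acid; 3 4-[(E)-3,3,3-triethoxyprop-1-en-1-yl]phenyl acetate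
Product: 6 3,4-O-[(E)-3-(4-acetoxyphenyl)-1-ethoxyprop-2-en-1-ylidene]-1,5-quinide (cis-fused cyclic ortho ester on the bicyclic lactone; both epimers at the ortho-ester carbon), via 1,5-quinide 5 (not isolated)
Conditions: 4 (1.25 equiv), Amberlyst 15 (H+), DMF/PhMe, reflux, Dean–Stark; cool, add 3 (1.0 equiv), 40 °C, 100 mbar (−EtOH); filter, Et3N, Et3N-deactivated silica
Reagents that add atoms: none
Why: Proposed new method: acid-catalysed dehydrative lactonisation (ring flip places CO2H and 5-OH 1,3-diaxial; water leaves azeotropically) gives the lactone, and in the same pot the dialkoxycarbenium ion from 3 is trapped by the now cis (axial O-4/equatorial O-3) diol in a transorthoesterification driven by ethanol removal, closing the dioxolane; the closest known reactions are the one-pot acetonide/lactone and benzylidene/lactone formations from quinic acid and cyclic ortho ester formation on sugar cis-diols, no C–O bond at a ring stereocentre is broken, and the new ortho-ester centre (mixture) is erased in step 4.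

Step 3
Reactants: 7 (E)-caffeic acid
Product: 8 (E)-3,4-diacetoxycinnamic acid
Conditions: Ac2O (2.5 equiv), pyridine, DMAP (cat.), 0 → 20 °C; aq. HCl work-up
Reagents that add atoms: acetic anhydride, CC(=O)OC(C)=O
Why: DMAP-catalysed O-acetylation (nucleophilic acyl substitution) of both phenols, with any mixed anhydride at the acid hydrolysed on work-up and the E-alkene untouched.

Step 4
Reactants: 6 3,4-O-[(E)-3-(4-acetoxyphenyl)-1-ethoxyprop-2-en-1-ylidene]-1,5-quinide; 8 (E)-3,4-diacetoxycinnamic acid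
Product: 11 3-O-[(E)-3,4-diacetoxycinnamoyl]-4-O-[(E)-4-acetoxycinnamoyl]-1,5-quinide, via 4-O-[(E)-4-acetoxycinnamoyl]-1,5-quinide 9 (not isolated), via (E)-3,4-diacetoxycinnamoyl chloride 10 (not isolated)
Conditions: (a) 6, AcOH/H2O 4:1, 20 °C, 15 min; evaporate, PhMe azeotrope; (b) 8, (COCl)2, DMF (cat.), CH2Cl2, 20 °C, evaporate; add (1.1 equiv) to crude 9, pyridine/CH2Cl2, DMAP (2 mol %), −15 → 0 °C
Reagents that add atoms: water, O; oxalyl chloride, O=C(Cl)C(=O)Cl (supplies the Cl of 10 only)
Why: Acid-catalysed ortho ester hydrolysis goes through the dioxolan-2-ylium ion and its hemi-ortho ester, which collapses by cleaving the bond to the equatorial O-3 (stereoelectronic control, King–Allbutt axial-ester rule) so the cinnamate stays on axial O-4, and the freed secondary equatorial 3-OH is then esterified by the acyl chloride (made by Vilsmeier-type activation) much faster than the tertiary 1-OH, with no ring stereocentre touched.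

Step 5
Reactants: 11 3-O-[(E)-3,4-diacetoxycinnamoyl]-4-O-[(E)-4-acetoxycinnamoyl]-1,5-quinide
Product: 12 3-O-(E)-caffeoyl-4-O-(E)-p-coumaroylquinic acid, (1R,3R,4S,5R)-3-{[(E)-3-(3,4-dihydroxyphenyl)prop-2-enoyl]oxy}-1,5-dihydroxy-4-{[(E)-3-(4-hydroxyphenyl)prop-2-enoyl]oxy}cyclohexane-1-carboxylic acid (CNP0077575.1)
Conditions: 1 M aq. HCl/THF 1:4, 20 °C, dark, 6–8 d; RP-C18
Reagents that add atoms: water, O
Why: Acid-catalysed acyl–oxygen (A_AC2) hydrolysis cleaves the strained bridged γ-lactone and the three aryl acetates well before the two conjugated cinnamate esters of secondary alcohols, keeps the C-5 configuration, and avoids base-type acyl migration; this is the established endgame for caffeoylquinic acids.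

## Compound list

1 | 4-iodophenyl acetate | CC(=O)Oc1ccc(I)cc1 | starting material
2 | triethyl orthoacrylate (3,3,3-triethoxyprop-1-ene) | C=CC(OCC)(OCC)OCC | starting material
3 | 4-[(E)-3,3,3-triethoxyprop-1-en-1-yl]phenyl acetate | CCOC(OCC)(OCC)/C=C/c1ccc(OC(C)=O)cc1 | intermediate
4 | (−)-quinic acid, (1S,3R,4S,5R)-1,3,4,5-tetrahydroxycyclohexane-1-carboxylic acid | O[C@H]1[C@H](O)C[C@](O)(C(=O)O)C[C@H]1O | starting material
5 | 1,5-quinide, (1S,3R,4R,5R)-1,3,4-trihydroxy-6-oxabicyclo[3.2.1]octan-7-one (not isolated) | O[C@H]1[C@H](OC2=O)C[C@@]2(O)C[C@H]1O | intermediate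
6 | 3,4-O-[(E)-3-(4-acetoxyphenyl)-1-ethoxyprop-2-en-1-ylidene]-1,5-quinide (ortho-ester carbon: both epimers) | O1[C@H]2[C@H](OC3=O)C[C@@]3(O)C[C@H]2OC1(OCC)/C=C/c1ccc(OC(C)=O)cc1 | intermediate
7 | (E)-caffeic acid | O=C(O)/C=C/c1ccc(O)c(O)c1 | starting material
8 | (E)-3,4-diacetoxycinnamic acid | CC(=O)Oc1ccc(/C=C/C(=O)O)cc1OC(C)=O | intermediate
9 | 4-O-[(E)-4-acetoxycinnamoyl]-1,5-quinide (not isolated) | CC(=O)Oc1ccc(/C=C/C(=O)O[C@H]2[C@H](OC3=O)C[C@@]3(O)C[C@H]2O)cc1 | intermediate
10 | (E)-3,4-diacetoxycinnamoyl chloride (not isolated) | CC(=O)Oc1ccc(/C=C/C(=O)Cl)cc1OC(C)=O | intermediate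
11 | 3-O-[(E)-3,4-diacetoxycinnamoyl]-4-O-[(E)-4-acetoxycinnamoyl]-1,5-quinide | CC(=O)Oc1ccc(/C=C/C(=O)O[C@H]2[C@H](OC3=O)C[C@@]3(O)C[C@H]2OC(=O)/C=C/c2ccc(OC(C)=O)c(OC(C)=O)c2)cc1 | intermediate
12 | 3-O-(E)-caffeoyl-4-O-(E)-p-coumaroylquinic acid | O=C(/C=C/c1ccc(O)cc1)O[C@H]1[C@H](O)C[C@](O)(C(=O)O)C[C@H]1OC(=O)/C=C/c1ccc(O)c(O)c1 | target

## Count and risks

Total steps: 5. Longest linear sequence: 4 steps (1/2 → 3 → 6 → 11 → 12; three steps from quinic acid).

Steps most likely to fail, in order: step 2, step 4, step 1.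

Step 2 (one-pot double cyclisation): 3 may be spent on the carboxylic acid or on residual water, or the acid-labile dioxolane may not survive filtration. The fallback sets out from 4 and rejoins the route at 11, handing regiocontrol to the innate reactivity order of the lactone (equatorial 3-OH > axial 4-OH > tertiary 1-OH) instead of to a ring. Quinic acid 4 is lactonised as in stage (a) and 1,5-quinide 5 is isolated. Heck coupling of 1 with acrylic acid (Pd(OAc)2, NaOAc, DMF, 90 °C) gives (E)-4-acetoxycinnamic acid F1, which oxalyl chloride/cat. DMF converts into (E)-4-acetoxycinnamoyl chloride F2. Quinide 5 is acylated with 1.0 equiv of 10 (pyridine/CH2Cl2, −20 °C) at the equatorial 3-OH to give 3-O-[(E)-3,4-diacetoxycinnamoyl]-1,5-quinide F3. Its axial 4-OH is then esterified with F2 (pyridine, DMAP cat., 0 °C) to give 11.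

Step 4 (opening and acylation): the hydroxy ester 9 can suffer 4→3 acyl migration or 1-O-acylation under pyridine/acyl chloride. The fallback sets out from 6 and rejoins at 12, and builds the caffeoyl unit on the molecule instead of transferring it. Compound 6 is opened to 9 as before. Heating 9 with Meldrum's acid (PhMe, 85 °C; neutral acyl-ketene transfer, secondary OH only) gives the malonate half-ester 3-O-(carboxyacetyl)-4-O-[(E)-4-acetoxycinnamoyl]-1,5-quinide F4. Knoevenagel–Doebner condensation of F4 with 3,4-dihydroxybenzaldehyde (pyridine, β-alanine cat., 50 °C, decarboxylative) gives 3-O-[(E)-caffeoyl]-4-O-[(E)-4-acetoxycinnamoyl]-1,5-quinide F5. The conditions of step 5 convert F5 into 12.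

Step 1 (Heck reaction on the ortho acrylate): β-ethoxide elimination may compete, or 3 may be lost on purification. The fallback sets out from 4 and 2 and rejoins at 11, making the aryl–vinyl bond last on an ordinary acrylate ester. Compounds 4 and 2 under the step-2 protocol give 3,4-O-(1-ethoxyprop-2-en-1-ylidene)-1,5-quinide F6. Aqueous 80 % AcOH opens it to 4-O-acryloyl-1,5-quinide F7. Acylation with 10 in pyridine gives 3-O-[(E)-3,4-diacetoxycinnamoyl]-4-O-acryloyl-1,5-quinide F8. Heck coupling of F8 with 1 (Pd(OAc)2, P(o-tol)3, NaOAc, DMF, 80 °C; the terminal acrylate reacts, the β-aryl cinnamate does not) gives 11.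

## Further compounds

F1 | step 2 | (E)-4-acetoxycinnamic acid | CC(=O)Oc1ccc(/C=C/C(=O)O)cc1
F2 | step 2 | (E)-4-acetoxycinnamoyl chloride | CC(=O)Oc1ccc(/C=C/C(=O)Cl)cc1
F3 | step 2 | 3-O-[(E)-3,4-diacetoxycinnamoyl]-1,5-quinide | O[C@H]1[C@H](OC2=O)C[C@@]2(O)C[C@H]1OC(=O)/C=C/c1ccc(OC(C)=O)c(OC(C)=O)c1
F4 | step 4 | 3-O-(carboxyacetyl)-4-O-[(E)-4-acetoxycinnamoyl]-1,5-quinide | CC(=O)Oc1ccc(/C=C/C(=O)O[C@H]2[C@H](OC3=O)C[C@@]3(O)C[C@H]2OC(=O)CC(=O)O)cc1
F5 | step 4 | 3-O-[(E)-caffeoyl]-4-O-[(E)-4-acetoxycinnamoyl]-1,5-quinide | CC(=O)Oc1ccc(/C=C/C(=O)O[C@H]2[C@H](OC3=O)C[C@@]3(O)C[C@H]2OC(=O)/C=C/c2ccc(O)c(O)c2)cc1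
F6 | step 1 | 3,4-O-(1-ethoxyprop-2-en-1-ylidene)-1,5-quinide | O1[C@H]2[C@H](OC3=O)C[C@@]3(O)C[C@H]2OC1(OCC)C=C
F7 | step 1 | 4-O-acryloyl-1,5-quinide | C=CC(=O)O[C@H]1[C@H](OC2=O)C[C@@]2(O)C[C@H]1O
F8 | step 1 | 3-O-[(E)-3,4-diacetoxycinnamoyl]-4-O-acryloyl-1,5-quinide | C=CC(=O)O[C@H]1[C@H](OC2=O)C[C@@]2(O)C[C@H]1OC(=O)/C=C/c1ccc(OC(C)=O)c(OC(C)=O)c1
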